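## Structural features

The target is a linear trimer of 7,8,4′-trihydroxyflavan units: each unit is a chroman (rings A and C) with a 4-hydroxyphenyl ring B at C2, C4 of unit 3 is bonded to C6 of unit 2, and C4 of unit 2 is bonded to C6 of unit 1. Units 3 and 2 are flavan-3-ols and unit 1 is a flavan-3,4-diol, so the molecule holds nine phenols, three secondary C3 alcohols and one benzylic C4 alcohol. The nine stereocentres form three contiguous C2–C3–C4 triads: unit 1 (2R,3R,4R) is all-cis, unit 2 (2R,3S,4R) is 2,3-trans-3,4-trans, and unit 3 (2R,3S,4S) is 2,3-trans-3,4-cis. The fragile groups are the pyrogallol-type A rings (oxidised once free, above all in base), the C4 hydroxyl of unit 1 (benzylic and para to O7, so ionised by acid and open to hydrogenolysis), and the doubly benzylic C4–H bonds of units 2 and 3. The real difficulty is that three rings built from the same atoms need three different relative configurations, and that both interflavan bonds join a hindered C4 to an A-ring carbon flanked by oxygen. The key step uses the cis relation in unit 3 between the C4 aryl group (ring A of unit 2) and O3: O1, C8a, C4a and C4 of unit 3 are taken as an ortho-quinone methide of ring A, and C2 and C3 with their two cis oxygens as a cyclic cis-enediol ether, so that ring C, the O1–C2 and C3–C4 bonds and the C3/C4 relation arise in one endo [4+2] addition. The acetal left at C2 then lets ring B enter trans to O3.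

## Logic of the disconnections

**43 ⇒ 42 ⇒ 41.** The nine aryl O–benzyl bonds and then the two O–Si bonds are cut first. Free pyrogallol rings cannot be carried through organometallic, acidic or oxidative steps, and the silylene ties the cis-diol of unit 1 and keeps its C4 oxygen a poor leaving group. The gain is that all earlier chemistry runs on air-stable ethers. The demand is a neutral hydrogenolysis that spares the benzylic C–O bonds of the three C rings.

**41 ⇒ 39.** The C3–O and C2–H bonds of unit 2 are cut. The all-trans triad of unit 2 is what a syn addition to a C2=C3 enol ether gives when it comes from the face opposite to the C4 substituent. Two stereocentres are removed and only C4 of unit 2 remains to be set. The forward step needs clean face selection by that one centre and an oxidation that leaves the silylene in place.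

**39 ⇒ 36 + 34.** The C3–C4 and O1–C2 bonds of unit 2 are cut, again through an ortho-quinone methide of ring A (37), now with a 2π partner that brings ring B. Ring C of unit 2 and its B ring fall away together. The forward step must set C4 of unit 2 under catalyst control in the presence of six remote stereocentres.

**36 ⇒ 17 + 31.** The C4–C4a bond of unit 2 is cut. This is the most convergent cut: it divides the trimer into the unit 3 part with ring A of unit 2 and the complete unit 1. The forward step needs only a free phenol with one open ortho position and an aldehyde, and must tolerate the silylene and the free C3 hydroxyl.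

**17 ⇒ 16 ⇒ 14 + 15.** The allyl ether is restored, then the C2–aryl bond of unit 3 is cut. The C2 acetal is a latent oxocarbenium ion, and an aryl nucleophile should enter opposite to O3 and to the C4 aryl group. Ring B becomes a commercial trifluoroborate. The forward step must ionise at C2 rather than at the ketal carbon.

**14 ⇒ 9 + 12 (key).** The O1–C2 and C3–C4 bonds of unit 3 are cut. One ring, two skeletal bonds and three stereocentres are removed, leaving a racemic carbinol and a symmetric alkene. The forward step must be endo- and face-selective. The design of 9 is kept with three deliberate features: the only free hydroxyl is the ortho one; the para oxygen of the other ring is an allyl ether (a free para phenol would divert to a para-quinone methide, and the allyl group later unmasks the phenol for the next annulation); and C4a of that ring is left unsubstituted for that annulation. Alkene 12 is used in excess over sieves because it is acid- and water-labile.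

**9 ⇒ 4 + 7; 4 ⇒ 2 ⇒ 1; 7 ⇒ 6 ⇒ 5; 12 ⇒ 10.** The diaryl carbinol C–C bond is cut by the same ortho-hydroxyalkylation. The phenol comes from an aldehyde by aryl migration, the aldehyde by stepwise etherification that uses the higher acidity of the 4-hydroxyl, and the dioxole by chlorination and elimination of the saturated ketal.

**31 ⇒ 29 ⇒ 28 ⇒ 27.** The C6–CHO bond, the C6–Br bond and the silylene are cut. C6 of unit 1 is para to O1 and ortho to O7, so it is the natural site for electrophilic bromination and later formylation.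

**27 ⇒ 24.** The C3–O and C4–O bonds of unit 1 are cut. The all-cis triad needs both oxygens on the face of the C2 aryl group, which is the hindered face. An iodo-acetoxylation followed by neighbouring-group displacement delivers exactly that face. The forward step needs iodine to add anti to the aryl group and must avoid iodinating the arenes.

**24 ⇒ 21 + 22; 21 ⇒ 19 ⇒ 18.** The C2–aryl bond of unit 1 is cut to a benzopyrylium equivalent and an aryl boronate. This sets the first stereocentre of unit 1 by a catalytic enantioselective addition and traces ring A and C2–C4 back to a commercial coumarin.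

**34 ⇒ 32.** The enamide comes from a nitrile by methyl addition and N-acetylation.

## Other disconnections considered

**Alternative 1:** The cut is at both C2–aryl bonds of units 2 and 3, made last. In the forward direction the bis(anomeric acetate) A2 would be ionised twice by BF3·OEt2 and two molecules of 15 would add to give A1. In its favour, one reagent and one operation make both ring B bonds, and the 3-O-acetates can direct each aryl group trans by participation. On this point it is better than the chosen plan, which relies on steric control alone at C2 of unit 3. Against it, A2 still needs two different annulations, because its two C rings have opposite C3/C4 relations. BF3 would also act on a trimer that contains the ionisable C4–O bond of unit 1, two doubly benzylic carbons and electron-rich A rings next to two cations. Mono-arylation, orthoester formation and intramolecular arylation are likely side paths. Structurally and mechanistically the bond made at unit 3 is the same as in step 8 of the chosen plan. In step count it saves one arylation but adds acetylation and deacetylation, so it is at best equal. The chosen plan is preferred because it uses BF3 only on a small fragment without unit 1.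

**Alternative 2:** The cut is at C4–C4a and O1–C2 of unit 2. In the forward direction, phenol A5 would add through C4a to the β-carbon of enal A4 under a diarylprolinol silyl ether, and the phenol oxygen would close on the aldehyde to give lactol A3. In its favour, iminium activation is not acidic. It is therefore gentler on the C4–O bond of unit 1 than the Brønsted acid of the chosen step 19, and on this point it is better. The control of C4 by a shielded iminium ion is equal in kind to the catalyst control of the chosen plan. Against it, A5 is a monophenol of moderate nucleophilicity with one hindered ortho position, whereas this cascade is established for naphthols and strongly activated phenols. A4 is also a deactivated, electron-rich β-aryl enal. A3 lacks both O3 and ring B of unit 2, so dehydration, epoxidation and aryl opening would follow, where the chosen plan needs a single hydroboration. Both routes end with an anti addition to a 4H-chromene, so the stereochemical logic is equal. The alternative is about three steps longer, including the synthesis of A4 from 31.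

Key step: step 7

Remark on catalysts: the sense of induction of the chiral catalysts in steps 7, 12 and 19 cannot be derived in advance; in steps 7 and 19 the enantiomer written is assumed to give the configuration shown, and its antipode is used if the sense is opposite. In step 12 the enantiomer of the diol is chosen by trial.

Remark on materials: 15, 18, 22 and 32 are taken as commercial.

Remark on descriptors: the geometry at C4 of unit 3 is the same from 14 to 43; its label is S in 14, 16, 17 and 43 and R in 36 to 42 only because substituent priorities change. For the same reason C3 of unit 1 is R in the free diol and S under the silylene.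

Step 1
Reactants: 1 2,3-dihydroxybenzaldehyde
Product: 2 2,3-bis(benzyloxy)benzaldehyde
Conditions: BnBr, K2CO3, DMF, 60 °C
Reagents that add atoms: benzyl bromide BrCc1ccccc1
Why: Double Williamson etherification; both phenols are alkylated under carbonate and the aldehyde is not touched.

Step 2
Reactants: 2 2,3-bis(benzyloxy)benzaldehyde
Product: 4 2,3-bis(benzyloxy)phenol, via aryl formate 3 (not isolated)
Conditions: mCPBA, CH2Cl2, rt; then K2CO3, MeOH, rt
Reagents that add atoms: 3-chloroperoxybenzoic acid OOC(=O)c1cccc(Cl)c1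
Why: Baeyer–Villiger oxidation of an electron-rich benzaldehyde (Dakin-type): the alkoxy-substituted aryl group migrates in preference to hydride, and the formate is methanolysed in the same flask.

Step 3
Reactants: 5 2,3,4-trihydroxybenzaldehyde
Product: 6 4-(allyloxy)-2,3-dihydroxybenzaldehyde
Conditions: allyl bromide, NaHCO3, DMF, 40 °C
Reagents that add atoms: allyl bromide C=CCBr
Why: Regioselective Williamson etherification: the 4-hydroxyl, para to the formyl group, is the most acidic and the only one ionised by hydrogen carbonate, while the 2-hydroxyl is held in a hydrogen bond to the carbonyl group.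

Step 4
Reactants: 6 4-(allyloxy)-2,3-dihydroxybenzaldehyde
Product: 7 4-(allyloxy)-2,3-bis(benzyloxy)benzaldehyde
Conditions: BnBr, K2CO3, DMF, 60 °C
Reagents that add atoms: benzyl bromide BrCc1ccccc1
Why: Williamson etherification of the two remaining phenols; the allyl ether is inert to these conditions.

Step 5
Reactants: 4 2,3-bis(benzyloxy)phenol; 7 4-(allyloxy)-2,3-bis(benzyloxy)benzaldehyde
Product: 9 racemic [4-(allyloxy)-2,3-bis(benzyloxy)phenyl][3,4-bis(benzyloxy)-2-hydroxyphenyl]methanol, via bromomagnesium phenoxide 8 (not isolated)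
Conditions: EtMgBr (1.0 equiv), Et2O, 0 °C; solvent exchange to CH2Cl2; 7, rt; aq NH4Cl
Reagents that add atoms: none
Why: Ortho-selective hydroxyalkylation of a magnesium phenoxide: in a non-coordinating solvent the aldehyde is bound to magnesium and delivered through a six-membered transition state to C6 of 4, the only free ortho carbon. The carbinol centre is formed racemic, which does not matter because it is flattened in step 7.

Step 6
Reactants: 10 2,2-dimethyl-1,3-dioxolane
Product: 12 2,2-dimethyl-1,3-dioxole, via 4-chloro-2,2-dimethyl-1,3-dioxolane 11 (not isolated)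
Conditions: N-chlorosuccinimide, azobis(isobutyronitrile) (cat.), PhCF3, 80 °C; then KOtBu, THF, 0 °C to rt; distillation
Reagents that add atoms: none
Why: Radical chlorination α to the ring oxygens followed by base-induced elimination of HCl from the α-chloro ether; the volatile enediol ether is distilled and used fresh.

Step 7
Reactants: 9 racemic [4-(allyloxy)-2,3-bis(benzyloxy)phenyl][3,4-bis(benzyloxy)-2-hydroxyphenyl]methanol; 12 2,2-dimethyl-1,3-dioxole
Product: 14 (2S,3S,4S)-4-[4-(allyloxy)-2,3-bis(benzyloxy)phenyl]-7,8-bis(benzyloxy)-2,3-(isopropylidenedioxy)chroman, via ortho-quinone methide 13 (not isolated)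
Conditions: 12 (4 equiv), (R)-3,3′-bis(2,4,6-triisopropylphenyl)-1,1′-binaphthalene-2,2′-diyl hydrogen phosphate (10 mol %), 5 Å molecular sieves, toluene, −20 °C to rt
Reagents that add atoms: none
Why: The phosphoric acid protonates the benzylic hydroxyl of 9 and water is lost to give the E-configured ortho-quinone methide 13, which stays hydrogen-bonded to the chiral phosphate through its carbonyl oxygen. The electron-rich dioxole 12 then adds to this electron-poor 1-oxadiene in an inverse-demand hetero-Diels–Alder reaction that is concerted but asynchronous, with C3–C4 bond formation ahead of O1–C2 closure. The closest known reaction type is the chiral phosphoric acid catalysed [4+2] cycloaddition of ortho-quinone methides from ortho-hydroxybenzhydrols with acyclic and cyclic enol ethers; a 1,3-dioxole has not been used in that setting, which is why this step is ranked the least certain. Ring C of unit 3 is closed by the cycloaddition itself as a six-membered ring in a [4+2] mode, and the dioxolane ring is carried in intact. At C2 and C3 the cis geometry of the dioxole fixes the cis ring fusion. The relation of C4 to C3 comes from the endo transition state, in which the dioxole oxygens lie under the oxadiene and O3 ends cis to the aryl group of the E-methide. The absolute configuration at C4, and with it at C3 and C2, is set by the face of 13 that the 3,3′-aryl groups of the phosphate leave open. The step needs chemoselective ionisation, secured because only the ortho-hydroxy ring can form a quinone methide while the para oxygen of the other ring is an allyl ether; it has no regiochemical question because 12 is symmetric; and 12 is protected from hydrolysis by the sieves and by its excess.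

Step 8
Reactants: 14 (2S,3S,4S)-4-[4-(allyloxy)-2,3-bis(benzyloxy)phenyl]-7,8-bis(benzyloxy)-2,3-(isopropylidenedioxy)chroman; 15 potassium [4-(benzyloxy)phenyl]trifluoroborate
Product: 16 (2R,3S,4S)-4-[4-(allyloxy)-2,3-bis(benzyloxy)phenyl]-7,8-bis(benzyloxy)-2-[4-(benzyloxy)phenyl]chroman-3-ol
Conditions: 15 (2 equiv), BF3·OEt2 (3 equiv), CH2Cl2/MeCN, −40 to 0 °C; aq NaHCO3
Reagents that add atoms: none
Why: Oxocarbenium arylation with an organotrifluoroborate: BF3 turns 15 into the aryldifluoroborane and ionises the exocyclic C2–O bond of the acetal to a benzopyranyl oxocarbenium ion. The aryl group is transferred to C2 from the face opposite to O3 and to the C4 aryl group, which both lie on the other face, so the 2,3-trans product should form. The 2-propyl residue left on O3 is lost as acetone on aqueous work-up.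

Step 9
Reactants: 16 (2R,3S,4S)-4-[4-(allyloxy)-2,3-bis(benzyloxy)phenyl]-7,8-bis(benzyloxy)-2-[4-(benzyloxy)phenyl]chroman-3-ol
Product: 17 (2R,3S,4S)-4-[2,3-bis(benzyloxy)-4-hydroxyphenyl]-7,8-bis(benzyloxy)-2-[4-(benzyloxy)phenyl]chroman-3-ol
Conditions: Pd(PPh3)4 (5 mol %), morpholine, THF, rt
Reagents that add atoms: none
Why: Tsuji–Trost deallylation: zerovalent palladium ionises the aryl allyl ether to a π-allyl complex that morpholine captures; benzyl ethers, the secondary alcohol and the stereocentres are not affected.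

Step 10
Reactants: 18 daphnetin (7,8-dihydroxy-2H-chromen-2-one)
Product: 19 7,8-bis(benzyloxy)-2H-chromen-2-one
Conditions: BnBr, K2CO3, DMF, 60 °C
Reagents that add atoms: benzyl bromide BrCc1ccccc1
Why: Double Williamson etherification of the catechol; the lactone is stable to carbonate in DMF.

Step 11
Reactants: 19 7,8-bis(benzyloxy)-2H-chromen-2-one
Product: 21 racemic 7,8-bis(benzyloxy)-2-ethoxy-2H-chromene, via lactol 20 (not isolated)
Conditions: iBu2AlH (1.1 equiv), CH2Cl2, −78 °C; then EtOH, pyridinium p-toluenesulfonate (cat.), rt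
Reagents that add atoms: ethanol CCO
Why: Partial reduction of the lactone to the lactol at low temperature, then acid-catalysed acetal formation through the benzopyrylium ion, which the 7-benzyloxy group stabilises.

Step 12
Reactants: 21 racemic 7,8-bis(benzyloxy)-2-ethoxy-2H-chromene; 22 [4-(benzyloxy)phenyl]boronic acid
Product: 24 (2S)-7,8-bis(benzyloxy)-2-[4-(benzyloxy)phenyl]-2H-chromene, via diethyl arylboronate 23 (not isolated)
Conditions: 22, EtOH, 4 Å molecular sieves (gives 23); then 21, threo-N,N′-dibenzyl-2,3-dihydroxybutanediamide (10 mol %, the enantiomer that furnishes (2S)-24), Yb(OTf)3 (5 mol %), EtOAc, −20 °C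
Reagents that add atoms: none
Why: Enantioselective boronate addition to a chromene acetal: the Lewis acid ionises the acetal to the benzopyrylium ion, and the aryl group is transferred from the boronate bound to the chiral diol. This sets C2, and both enantiomers of 21 converge because the acetal centre is lost in the cation.

Step 13
Reactants: 24 (2S)-7,8-bis(benzyloxy)-2-[4-(benzyloxy)phenyl]-2H-chromene
Product: 27 (2R,3R,4R)-7,8-bis(benzyloxy)-2-[4-(benzyloxy)phenyl]chroman-3,4-diol, via trans-iodo acetate 25 (not isolated), via cis-diol monoacetate 26 (not isolated)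
Conditions: I2 (1.05 equiv), AgOAc (2.2 equiv), AcOH, rt; then H2O, 50 °C; then K2CO3, MeOH, rt
Reagents that add atoms: silver acetate CC(=O)[O-].[Ag+]
Why: Woodward cis-hydroxylation: acetyl hypoiodite places iodine on C3 anti to the C2 aryl group and acetate on benzylic C4. Silver-assisted displacement of iodide by the neighbouring acetate inverts C3 and forms a cis-fused acetoxonium ion on the face of the aryl group, which water opens to the monoacetate. C3 is set by that inversion and C4 by the cis fusion of the five-membered cation, so the all-cis diol should result after methanolysis.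

Step 14
Reactants: 27 (2R,3R,4R)-7,8-bis(benzyloxy)-2-[4-(benzyloxy)phenyl]chroman-3,4-diol
Product: 28 (2R,3S,4R)-7,8-bis(benzyloxy)-2-[4-(benzyloxy)phenyl]-3,4-(di-tert-butylsilylenedioxy)chroman
Conditions: tBu2Si(OTf)2, 2,6-lutidine, CH2Cl2, 0 °C
Reagents that add atoms: di-tert-butylsilyl bis(trifluoromethanesulfonate) CC(C)(C)[Si](OS(=O)(=O)C(F)(F)F)(OS(=O)(=O)C(F)(F)F)C(C)(C)C
Why: Cyclic silylene formation across the cis-1,2-diol with the bis(triflate) and a hindered base; the benzylic C4 oxygen becomes a silyl ether, a poor leaving group.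

Step 15
Reactants: 28 (2R,3S,4R)-7,8-bis(benzyloxy)-2-[4-(benzyloxy)phenyl]-3,4-(di-tert-butylsilylenedioxy)chroman
Product: 29 (2R,3S,4R)-7,8-bis(benzyloxy)-2-[4-(benzyloxy)phenyl]-6-bromo-3,4-(di-tert-butylsilylenedioxy)chroman
Conditions: N-bromosuccinimide (1.05 equiv), MeCN, 0 °C
Reagents that add atoms: N-bromosuccinimide O=C1CCC(=O)N1Br
Why: Electrophilic aromatic bromination: C6 is para to O1 and ortho to the 7-benzyloxy group and is the most nucleophilic free position; C5 and ring B are each activated by one oxygen only.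

Step 16
Reactants: 29 (2R,3S,4R)-7,8-bis(benzyloxy)-2-[4-(benzyloxy)phenyl]-6-bromo-3,4-(di-tert-butylsilylenedioxy)chroman
Product: 31 (2R,3S,4R)-7,8-bis(benzyloxy)-2-[4-(benzyloxy)phenyl]-3,4-(di-tert-butylsilylenedioxy)chroman-6-carbaldehyde, via aryllithium 30 (not isolated)
Conditions: n-BuLi (1.1 equiv), THF, −78 °C; DMF; aq NH4Cl
Reagents that add atoms: N,N-dimethylformamide CN(C)C=O
Why: Bromine–lithium exchange and formylation of the aryllithium with DMF; the hindered silylene and the benzyl ethers tolerate butyllithium at −78 °C.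

Step 17
Reactants: 32 4-(benzyloxy)benzonitrile
Product: 34 N-[1-[4-(benzyloxy)phenyl]ethenyl]acetamide, via N-magnesio ketimine 33 (not isolated)
Conditions: MeMgBr, THF, 0 °C to reflux; then Ac2O, 0 °C to rt
Reagents that add atoms: methylmagnesium bromide C[Mg]Br; acetic anhydride CC(=O)OC(C)=O
Why: Grignard addition to the nitrile gives the metallated ketimine, which is N-acetylated and tautomerises to the conjugated enamide.

Step 18
Reactants: 17 (2R,3S,4S)-4-[2,3-bis(benzyloxy)-4-hydroxyphenyl]-7,8-bis(benzyloxy)-2-[4-(benzyloxy)phenyl]chroman-3-ol; 31 (2R,3S,4R)-7,8-bis(benzyloxy)-2-[4-(benzyloxy)phenyl]-3,4-(di-tert-butylsilylenedioxy)chroman-6-carbaldehyde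
Product: 36 diaryl carbinol joining C4a of ring A of unit 2 to C6 of unit 1 (both carbinol epimers), via bromomagnesium phenoxide 35 (not isolated)
Conditions: EtMgBr (1.0 equiv), Et2O, 0 °C; solvent exchange to CH2Cl2; 31, rt; aq NH4Cl
Reagents that add atoms: none
Why: The same ortho-selective hydroxyalkylation of a magnesium phenoxide as in step 5: one equivalent of Grignard reagent deprotonates only the phenol, and the aldehyde is delivered to the single free ortho carbon, since the para position carries unit 3. The carbinol epimers are carried on together because the centre is flattened in step 19.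

Step 19
Reactants: 36 diaryl carbinol joining C4a of ring A of unit 2 to C6 of unit 1; 34 N-[1-[4-(benzyloxy)phenyl]ethenyl]acetamide
Product: 39 (4R)-2,4-disubstituted 4H-chromene of unit 2 carrying ring B at C2 and unit 1 at C4, via ortho-quinone methide 37 (not isolated), via 2-acetamidochroman 38 (not isolated)
Conditions: 34 (1.5 equiv), (R)-3,3′-bis(2,4,6-triisopropylphenyl)-1,1′-binaphthalene-2,2′-diyl hydrogen phosphate (10 mol %), 4 Å molecular sieves, CH2Cl2, 0 °C to rt; then pyridinium p-toluenesulfonate (cat.), 40 °C, under argon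
Reagents that add atoms: none
Why: Chiral phosphoric acid catalysed addition of an enamide to an ortho-quinone methide, a known route to 2,4-diaryl-4H-chromenes: 36 loses water, the enamide held by the phosphate through its N–H adds with its terminal carbon to the methide carbon, the phenol closes on the N-acyliminium carbon, and mild acid eliminates acetamide. C4 of unit 2 is set by the catalyst-controlled face of the methide.

Step 20
Reactants: 39 (4R)-2,4-disubstituted 4H-chromene of unit 2
Product: 41 nona-O-benzyl ether of 43 carrying the 3,4-O-(di-tert-butylsilylene) group on unit 1, via C3 alkylborane 40 (not isolated)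
Conditions: BH3·THF (excess), THF, 0 °C to rt; then 30% H2O2, aq NaOH, 0 °C
Reagents that add atoms: hydrogen peroxide OO
Why: Hydroboration–oxidation of an enol ether: boron adds to C3 and hydrogen to C2 in a syn fashion from the face opposite to the C4 aryl group, and oxidation proceeds with retention. O3 therefore ends trans to both aryl groups, the course known for 2-aryl-4H-chromenes and 1-aryl glycals.

Step 21
Reactants: 41 nona-O-benzyl ether of 43 carrying the 3,4-O-(di-tert-butylsilylene) group on unit 1
Product: 42 nona-O-benzyl ether of 43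
Conditions: HF·pyridine, pyridine, THF, 0 °C to rt
Reagents that add atoms: none
Why: Fluoride cleaves both Si–O bonds; the pyridine buffer keeps the medium too weakly acidic to ionise the C4 hydroxyl of unit 1 while the phenols are still benzylated.

Step 22
Reactants: 42 nona-O-benzyl ether of 43
Product: 43 CNP0140823.3
Conditions: H2 (1 atm), Pd(OH)2/C, THF/MeOH, rt
Reagents that add atoms: none
Why: Hydrogenolysis of the nine aryl benzyl ethers under neutral conditions; these are cleaved much faster than the ring C benzylic C–O bonds and the free C4 alcohol, and the product is obtained by filtration and evaporation without exposure to acid or base.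

## Compound list

1 | 2,3-dihydroxybenzaldehyde | O=Cc1cccc(O)c1O | starting material
2 | 2,3-bis(benzyloxy)benzaldehyde | O=Cc1cccc(OCc2ccccc2)c1OCc1ccccc1 | intermediate
3 | 2,3-bis(benzyloxy)phenyl formate | O=COc1cccc(OCc2ccccc2)c1OCc1ccccc1 | intermediate
4 | 2,3-bis(benzyloxy)phenol | Oc1cccc(OCc2ccccc2)c1OCc1ccccc1 | intermediate
5 | 2,3,4-trihydroxybenzaldehyde | O=Cc1ccc(O)c(O)c1O | starting material
6 | 4-(allyloxy)-2,3-dihydroxybenzaldehyde | C=CCOc1ccc(C=O)c(O)c1O | intermediate
7 | 4-(allyloxy)-2,3-bis(benzyloxy)benzaldehyde | C=CCOc1ccc(C=O)c(OCc2ccccc2)c1OCc1ccccc1 | intermediate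
8 | bromomagnesium 2,3-bis(benzyloxy)phenoxide | Br[Mg]Oc1cccc(OCc2ccccc2)c1OCc1ccccc1 | intermediate
9 | racemic [4-(allyloxy)-2,3-bis(benzyloxy)phenyl][3,4-bis(benzyloxy)-2-hydroxyphenyl]methanol | C=CCOc1ccc(C(O)c2ccc(OCc3ccccc3)c(OCc3ccccc3)c2O)c(OCc2ccccc2)c1OCc1ccccc1 | intermediate
10 | 2,2-dimethyl-1,3-dioxolane | CC1(C)OCCO1 | starting material
11 | racemic 4-chloro-2,2-dimethyl-1,3-dioxolane | CC1(C)OCC(Cl)O1 | intermediate
12 | 2,2-dimethyl-1,3-dioxole | CC1(C)OC=CO1 | intermediate
13 | (6E)-6-{[4-(allyloxy)-2,3-bis(benzyloxy)phenyl]methylidene}-2,3-bis(benzyloxy)cyclohexa-2,4-dien-1-one (ortho-quinone methide) | O=C1/C(=C/c2ccc(OCC=C)c(OCc3ccccc3)c2OCc2ccccc2)C=CC(OCc2ccccc2)=C1OCc1ccccc1 | intermediate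
14 | (2S,3S,4S)-4-[4-(allyloxy)-2,3-bis(benzyloxy)phenyl]-7,8-bis(benzyloxy)-2,3-(isopropylidenedioxy)chroman (cis-fused acetonide, aryl cis to O3) | C=CCOc1ccc([C@H]2c3ccc(OCc4ccccc4)c(OCc4ccccc4)c3O[C@H]3OC(C)(C)O[C@@H]23)c(OCc2ccccc2)c1OCc1ccccc1 | intermediate
15 | potassium [4-(benzyloxy)phenyl]trifluoroborate | [K+].F[B-](F)(F)c1ccc(OCc2ccccc2)cc1 | starting material
16 | (2R,3S,4S)-4-[4-(allyloxy)-2,3-bis(benzyloxy)phenyl]-7,8-bis(benzyloxy)-2-[4-(benzyloxy)phenyl]chroman-3-ol (2,3-trans-3,4-cis) | C=CCOc1ccc([C@H]2c3ccc(OCc4ccccc4)c(OCc4ccccc4)c3O[C@H](c3ccc(OCc4ccccc4)cc3)[C@H]2O)c(OCc2ccccc2)c1OCc1ccccc1 | intermediate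
17 | (2R,3S,4S)-4-[2,3-bis(benzyloxy)-4-hydroxyphenyl]-7,8-bis(benzyloxy)-2-[4-(benzyloxy)phenyl]chroman-3-ol | Oc1ccc([C@H]2c3ccc(OCc4ccccc4)c(OCc4ccccc4)c3O[C@H](c3ccc(OCc4ccccc4)cc3)[C@H]2O)c(OCc2ccccc2)c1OCc1ccccc1 | intermediate
18 | daphnetin (7,8-dihydroxy-2H-chromen-2-one) | O=c1ccc2ccc(O)c(O)c2o1 | starting material
19 | 7,8-bis(benzyloxy)-2H-chromen-2-one | O=c1ccc2ccc(OCc3ccccc3)c(OCc3ccccc3)c2o1 | intermediate
20 | 7,8-bis(benzyloxy)-2H-chromen-2-ol (lactol, racemic) | OC1C=Cc2ccc(OCc3ccccc3)c(OCc3ccccc3)c2O1 | intermediate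
21 | racemic 7,8-bis(benzyloxy)-2-ethoxy-2H-chromene | CCOC1C=Cc2ccc(OCc3ccccc3)c(OCc3ccccc3)c2O1 | intermediate
22 | [4-(benzyloxy)phenyl]boronic acid | OB(O)c1ccc(OCc2ccccc2)cc1 | starting material
23 | diethyl [4-(benzyloxy)phenyl]boronate | CCOB(OCC)c1ccc(OCc2ccccc2)cc1 | intermediate
24 | (2S)-7,8-bis(benzyloxy)-2-[4-(benzyloxy)phenyl]-2H-chromene | c1ccccc1COc1ccc([C@H]2Oc3c(ccc(OCc4ccccc4)c3OCc3ccccc3)C=C2)cc1 | intermediate
25 | 4-acetoxy-7,8-bis(benzyloxy)-2-[4-(benzyloxy)phenyl]-3-iodochroman, iodine trans to the C2 aryl group, acetate trans to iodine | c1ccccc1COc1ccc([C@H]2Oc3c(ccc(OCc4ccccc4)c3OCc3ccccc3)[C@@H](OC(C)=O)[C@@H]2I)cc1 | intermediate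
26 | all-cis 4-acetoxy-7,8-bis(benzyloxy)-2-[4-(benzyloxy)phenyl]chroman-3-ol (drawn as the 4-acetate; the 3-acetate regioisomer is equivalent for the next operation) | c1ccccc1COc1ccc([C@H]2Oc3c(ccc(OCc4ccccc4)c3OCc3ccccc3)[C@@H](OC(C)=O)[C@H]2O)cc1 | intermediate
27 | (2R,3R,4R)-7,8-bis(benzyloxy)-2-[4-(benzyloxy)phenyl]chroman-3,4-diol (2,3-cis-3,4-cis) | c1ccccc1COc1ccc([C@H]2Oc3c(ccc(OCc4ccccc4)c3OCc3ccccc3)[C@@H](O)[C@H]2O)cc1 | intermediate
28 | (2R,3S,4R)-7,8-bis(benzyloxy)-2-[4-(benzyloxy)phenyl]-3,4-(di-tert-butylsilylenedioxy)chroman (all-cis) | c1ccccc1COc1ccc([C@H]2Oc3c(ccc(OCc4ccccc4)c3OCc3ccccc3)[C@@H](O5)[C@H]2O[Si]5(C(C)(C)C)C(C)(C)C)cc1 | intermediate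
29 | 6-bromo derivative of 28 | c1ccccc1COc1ccc([C@H]2Oc3c(cc(Br)c(OCc4ccccc4)c3OCc3ccccc3)[C@@H](O5)[C@H]2O[Si]5(C(C)(C)C)C(C)(C)C)cc1 | intermediate
30 | 6-lithio derivative of 28 | c1ccccc1COc1ccc([C@H]2Oc3c(cc([Li])c(OCc4ccccc4)c3OCc3ccccc3)[C@@H](O5)[C@H]2O[Si]5(C(C)(C)C)C(C)(C)C)cc1 | intermediate
31 | (2R,3S,4R)-7,8-bis(benzyloxy)-2-[4-(benzyloxy)phenyl]-3,4-(di-tert-butylsilylenedioxy)chroman-6-carbaldehyde | c1ccccc1COc1ccc([C@H]2Oc3c(cc(C=O)c(OCc4ccccc4)c3OCc3ccccc3)[C@@H](O5)[C@H]2O[Si]5(C(C)(C)C)C(C)(C)C)cc1 | intermediate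
32 | 4-(benzyloxy)benzonitrile | N#Cc1ccc(OCc2ccccc2)cc1 | starting material
33 | N-(bromomagnesio) imine of 1-[4-(benzyloxy)phenyl]ethanone | CC(=N[Mg]Br)c1ccc(OCc2ccccc2)cc1 | intermediate
34 | N-[1-[4-(benzyloxy)phenyl]ethenyl]acetamide | C=C(NC(C)=O)c1ccc(OCc2ccccc2)cc1 | intermediate
35 | bromomagnesium phenoxide of 17 | Br[Mg]Oc1ccc([C@H]2c3ccc(OCc4ccccc4)c(OCc4ccccc4)c3O[C@H](c3ccc(OCc4ccccc4)cc3)[C@H]2O)c(OCc2ccccc2)c1OCc1ccccc1 | intermediate
36 | {3,4-bis(benzyloxy)-2-hydroxy-5-[(2R,3S,4R)-7,8-bis(benzyloxy)-2-(4-benzyloxyphenyl)-3-hydroxychroman-4-yl]phenyl}[(2R,3S,4R)-7,8-bis(benzyloxy)-2-(4-benzyloxyphenyl)-3,4-(di-tert-butylsilylenedioxy)chroman-6-yl]methanol, both carbinol epimers | c1ccccc1COc1ccc([C@H]2Oc3c(cc(C(O)c5cc([C@H]6c7ccc(OCc8ccccc8)c(OCc8ccccc8)c7O[C@H](c7ccc(OCc8ccccc8)cc7)[C@H]6O)c(OCc6ccccc6)c(OCc6ccccc6)c5O)c(OCc4ccccc4)c3OCc3ccccc3)[C@@H](O4)[C@H]2O[Si]4(C(C)(C)C)C(C)(C)C)cc1 | intermediate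
37 | E ortho-quinone methide of ring A of unit 2 from 36 (methide carbon bonded to C6 of unit 1) | c1ccccc1COc1ccc([C@H]2Oc3c(cc(/C=C5\C=C([C@H]6c7ccc(OCc8ccccc8)c(OCc8ccccc8)c7O[C@H](c7ccc(OCc8ccccc8)cc7)[C@H]6O)C(OCc6ccccc6)=C(OCc6ccccc6)C5=O)c(OCc4ccccc4)c3OCc3ccccc3)[C@@H](O4)[C@H]2O[Si]4(C(C)(C)C)C(C)(C)C)cc1 | intermediate
38 | 2-acetamido-2-[4-(benzyloxy)phenyl]chroman of unit 2, (4R), mixture at C2 | c1ccccc1COc1ccc([C@H]2Oc3c(cc([C@@H]4c5cc([C@H]6c7ccc(OCc8ccccc8)c(OCc8ccccc8)c7O[C@H](c7ccc(OCc8ccccc8)cc7)[C@H]6O)c(OCc6ccccc6)c(OCc6ccccc6)c5OC(NC(C)=O)(c5ccc(OCc6ccccc6)cc5)C4)c(OCc4ccccc4)c3OCc3ccccc3)[C@@H](O4)[C@H]2O[Si]4(C(C)(C)C)C(C)(C)C)cc1 | intermediate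
39 | (4R)-7,8-bis(benzyloxy)-2-[4-(benzyloxy)phenyl]-4H-chromene of unit 2, with the unit 3 flavan-3-ol at C6 and the silylene-protected unit 1 (through its C6) at C4 | c1ccccc1COc1ccc([C@H]2Oc3c(cc([C@@H]4c5cc([C@H]6c7ccc(OCc8ccccc8)c(OCc8ccccc8)c7O[C@H](c7ccc(OCc8ccccc8)cc7)[C@H]6O)c(OCc6ccccc6)c(OCc6ccccc6)c5OC(c5ccc(OCc6ccccc6)cc5)=C4)c(OCc4ccccc4)c3OCc3ccccc3)[C@@H](O4)[C@H]2O[Si]4(C(C)(C)C)C(C)(C)C)cc1 | intermediate
40 | C3 alkylborane of unit 2 (boron trans to both aryl groups; the unit 3 hydroxyl as its borate ester) | c1ccccc1COc1ccc([C@H]2Oc3c(cc([C@@H]4c5cc([C@H]6c7ccc(OCc8ccccc8)c(OCc8ccccc8)c7O[C@H](c7ccc(OCc8ccccc8)cc7)[C@H]6OB)c(OCc6ccccc6)c(OCc6ccccc6)c5O[C@H](c5ccc(OCc6ccccc6)cc5)[C@H]4B)c(OCc4ccccc4)c3OCc3ccccc3)[C@@H](O4)[C@H]2O[Si]4(C(C)(C)C)C(C)(C)C)cc1 | intermediate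
41 | nona-O-benzyl ether of 43 with the 3,4-O-(di-tert-butylsilylene) group on unit 1; unit 1 (2R,3S,4R), unit 2 (2R,3S,4R), unit 3 (2R,3S,4R) | c1ccccc1COc1ccc([C@H]2Oc3c(cc([C@@H]4c5cc([C@H]6c7ccc(OCc8ccccc8)c(OCc8ccccc8)c7O[C@H](c7ccc(OCc8ccccc8)cc7)[C@H]6O)c(OCc6ccccc6)c(OCc6ccccc6)c5O[C@H](c5ccc(OCc6ccccc6)cc5)[C@H]4O)c(OCc4ccccc4)c3OCc3ccccc3)[C@@H](O4)[C@H]2O[Si]4(C(C)(C)C)C(C)(C)C)cc1 | intermediate
42 | nona-O-benzyl ether of 43 (all nine phenols benzylated, four hydroxyls free); unit 1 (2R,3R,4R), unit 2 (2R,3S,4R), unit 3 (2R,3S,4R) | c1ccccc1COc1ccc([C@H]2Oc3c(cc([C@@H]4c5cc([C@H]6c7ccc(OCc8ccccc8)c(OCc8ccccc8)c7O[C@H](c7ccc(OCc8ccccc8)cc7)[C@H]6O)c(OCc6ccccc6)c(OCc6ccccc6)c5O[C@H](c5ccc(OCc6ccccc6)cc5)[C@H]4O)c(OCc4ccccc4)c3OCc3ccccc3)[C@@H](O)[C@H]2O)cc1 | intermediate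
43 | CNP0140823.3; unit 1 (2R,3R,4R), unit 2 (2R,3S,4R), unit 3 (2R,3S,4S) | Oc1ccc([C@H]2Oc3c(cc([C@@H]4c5cc([C@H]6c7ccc(O)c(O)c7O[C@H](c7ccc(O)cc7)[C@H]6O)c(O)c(O)c5O[C@H](c5ccc(O)cc5)[C@H]4O)c(O)c3O)[C@@H](O)[C@H]2O)cc1 | target

## Step count and least certain steps

Total: 22 steps. Longest linear sequence: 12 steps (steps 10 to 16 and 18 to 22, from 18). The unit 3 branch (steps 1, 2, 5, 7, 8, 9) joins at step 18.

**Step 7 (key step).** The dioxole may be consumed by acid-catalysed hydrolysis or oligomerisation faster than it is trapped by the quinone methide. The ortho-benzyloxy group on the methide aryl ring may also twist that ring and lower endo and facial selectivity.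

**Step 8.** Ionisation may occur at the ketal carbon instead of C2, with loss of the acetonide or aryl transfer to the wrong carbon, or the aryl group may be delivered with poor face selectivity. Fallback, from 14 back to 16: aqueous acetic acid would hydrolyse the acetonide to the lactol diol F1, and Ac2O in pyridine would give the diacetate F2. BF3·OEt2 and 15 would then ionise only the anomeric acetate, with the C3 acetate closing to a dioxolanylium ion that blocks its own face. The aryl group would enter trans to give the 3-O-acetate F3, and K2CO3 in MeOH would give 16.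

**Step 13.** Competing iodination of the electron-rich arenes, or ionisation at benzylic C4 in warm aqueous acetic acid with loss of the cis relation, are the likely failures. Fallback, from 24 back to 27: N-bromosuccinimide in wet THF would give the bromohydrin F4, with bromine at C3 anti to the aryl group and hydroxyl at C4. K2CO3 would close it to the epoxide F5 on the face of the aryl group. CO2 with catalytic Bu4NBr would convert the epoxide into the cis-fused cyclic carbonate F6, with net retention at C4 by two inversions. K2CO3 in MeOH would release 27.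

**Step 19.** Catalyst and substrate may be mismatched, giving poor diastereoselection at C4 of unit 2, and the 4H-chromene may lose hydride to air to form a flavylium ion. Fallback, from 36 back to 41: the same phosphoric acid catalysis with ethyl vinyl ether, the best-established 2π partner, would give the 2-ethoxychroman F7. Me3SiOTf and iPr2NEt would eliminate ethanol to the 4H-chromene F8. Dimethyldioxirane would epoxidise the enol ether anti to the C4 aryl group to F9. The aryl cuprate from (4-benzyloxyphenyl)magnesium bromide and CuI would open the epoxide at C2 with inversion to give 41.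

**Step 22.** Hydrogenolysis of the free benzylic C4–O bond of unit 1, or of a ring C C2–O bond, may compete once the phenols are free. Fallback, from 41 back to 43: hydrogenolysis would be run first on 41, where C4–O is still a silyl ether, to give the silylene-protected polyphenol F10. The silylene would then be removed with Et3N·3HF in THF under argon to give 43.

## Further compounds

F1 | step 8 | (3S,4S)-4-[4-(allyloxy)-2,3-bis(benzyloxy)phenyl]-7,8-bis(benzyloxy)chroman-2,3-diol, anomeric mixture | C=CCOc1ccc([C@H]2c3ccc(OCc4ccccc4)c(OCc4ccccc4)c3OC(O)[C@H]2O)c(OCc2ccccc2)c1OCc1ccccc1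
F2 | step 8 | 2,3-di-O-acetate of F1, anomeric mixture | C=CCOc1ccc([C@H]2c3ccc(OCc4ccccc4)c(OCc4ccccc4)c3OC(OC(C)=O)[C@H]2OC(C)=O)c(OCc2ccccc2)c1OCc1ccccc1
F3 | step 8 | 3-O-acetate of 16 | C=CCOc1ccc([C@H]2c3ccc(OCc4ccccc4)c(OCc4ccccc4)c3O[C@H](c3ccc(OCc4ccccc4)cc3)[C@H]2OC(C)=O)c(OCc2ccccc2)c1OCc1ccccc1
F4 | step 13 | 7,8-bis(benzyloxy)-2-[4-(benzyloxy)phenyl]-3-bromochroman-4-ol, bromine trans to the C2 aryl group, hydroxyl trans to bromine | c1ccccc1COc1ccc([C@H]2Oc3c(ccc(OCc4ccccc4)c3OCc3ccccc3)[C@@H](O)[C@@H]2Br)cc1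
F5 | step 13 | 3,4-epoxide of 24 on the face of the C2 aryl group | c1ccccc1COc1ccc([C@H]2Oc3c(ccc(OCc4ccccc4)c3OCc3ccccc3)[C@H]4O[C@@H]24)cc1
F6 | step 13 | cyclic 3,4-carbonate of 27 (all-cis) | c1ccccc1COc1ccc([C@H]2Oc3c(ccc(OCc4ccccc4)c3OCc3ccccc3)[C@@H](O5)[C@H]2OC5=O)cc1
F7 | step 19 | 2-ethoxychroman of unit 2 (ethoxy cis to the C4 substituent) with unit 3 at C6 and silylene-protected unit 1 at C4 | c1ccccc1COc1ccc([C@H]2Oc3c(cc([C@@H]4c5cc([C@H]6c7ccc(OCc8ccccc8)c(OCc8ccccc8)c7O[C@H](c7ccc(OCc8ccccc8)cc7)[C@H]6O)c(OCc6ccccc6)c(OCc6ccccc6)c5O[C@H](OCC)C4)c(OCc4ccccc4)c3OCc3ccccc3)[C@@H](O4)[C@H]2O[Si]4(C(C)(C)C)C(C)(C)C)cc1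
F8 | step 19 | 2-unsubstituted 4H-chromene of unit 2 from F7 | c1ccccc1COc1ccc([C@H]2Oc3c(cc([C@@H]4c5cc([C@H]6c7ccc(OCc8ccccc8)c(OCc8ccccc8)c7O[C@H](c7ccc(OCc8ccccc8)cc7)[C@H]6O)c(OCc6ccccc6)c(OCc6ccccc6)c5OC=C4)c(OCc4ccccc4)c3OCc3ccccc3)[C@@H](O4)[C@H]2O[Si]4(C(C)(C)C)C(C)(C)C)cc1
F9 | step 19 | 2,3-epoxide of F8, oxygen trans to the C4 substituent | c1ccccc1COc1ccc([C@H]2Oc3c(cc([C@@H]4c5cc([C@H]6c7ccc(OCc8ccccc8)c(OCc8ccccc8)c7O[C@H](c7ccc(OCc8ccccc8)cc7)[C@H]6O)c(OCc6ccccc6)c(OCc6ccccc6)c5O[C@H]6O[C@H]64)c(OCc4ccccc4)c3OCc3ccccc3)[C@@H](O4)[C@H]2O[Si]4(C(C)(C)C)C(C)(C)C)cc1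
F10 | step 22 | 43 carrying the 3,4-O-(di-tert-butylsilylene) group on unit 1, all phenols free | Oc1ccc([C@H]2Oc3c(cc([C@@H]4c5cc([C@H]6c7ccc(O)c(O)c7O[C@H](c7ccc(O)cc7)[C@H]6O)c(O)c(O)c5O[C@H](c5ccc(O)cc5)[C@H]4O)c(O)c3O)[C@@H](O8)[C@H]2O[Si]8(C(C)(C)C)C(C)(C)C)cc1
A1 | alternative 1 | protected trimer with 3-O-acetates in units 2 and 3 and the silylene on unit 1 | c9ccccc9COc1ccc([C@H]2Oc3c(cc([C@@H]4c5cc([C@H]6c7ccc(OCc9ccccc9)c(OCc9ccccc9)c7O[C@H](c8ccc(OCc9ccccc9)cc8)[C@H]6OC(C)=O)c(OCc9ccccc9)c(OCc9ccccc9)c5O[C@H](c8ccc(OCc9ccccc9)cc8)[C@H]4OC(C)=O)c(OCc9ccccc9)c3OCc9ccccc9)[C@@H](O8)[C@H]2O[Si]8(C(C)(C)C)C(C)(C)C)cc1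
A2 | alternative 1 | bis-lactol core as its tetraacetate (2,3-di-O-acetyl in units 2 and 3, anomeric mixtures) | c9ccccc9COc1ccc([C@H]2Oc3c(cc([C@@H]4c5cc([C@H]6c7ccc(OCc9ccccc9)c(OCc9ccccc9)c7OC(OC(C)=O)[C@H]6OC(C)=O)c(OCc9ccccc9)c(OCc9ccccc9)c5OC(OC(C)=O)[C@H]4OC(C)=O)c(OCc9ccccc9)c3OCc9ccccc9)[C@@H](O8)[C@H]2O[Si]8(C(C)(C)C)C(C)(C)C)cc1
A3 | alternative 2 | protected trimer with unit 2 as a 4-aryl-chroman-2-ol (anomeric mixture) | c9ccccc9COc1ccc([C@H]2Oc3c(cc([C@@H]4c5cc([C@H]6c7ccc(OCc9ccccc9)c(OCc9ccccc9)c7O[C@H](c8ccc(OCc9ccccc9)cc8)[C@H]6OCc9ccccc9)c(OCc9ccccc9)c(OCc9ccccc9)c5OC(O)C4)c(OCc9ccccc9)c3OCc9ccccc9)[C@@H](O8)[C@H]2O[Si]8(C(C)(C)C)C(C)(C)C)cc1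
A4 | alternative 2 | (E)-3-[unit 1 C6]prop-2-enal, the two-carbon homologue of 31 | c1ccccc1COc1ccc([C@H]2Oc3c(cc(/C=C/C=O)c(OCc4ccccc4)c3OCc3ccccc3)[C@@H](O5)[C@H]2O[Si]5(C(C)(C)C)C(C)(C)C)cc1
A5 | alternative 2 | O3-benzyl ether of 17 | Oc1ccc([C@H]2c3ccc(OCc4ccccc4)c(OCc4ccccc4)c3O[C@H](c3ccc(OCc4ccccc4)cc3)[C@H]2OCc2ccccc2)c(OCc2ccccc2)c1OCc1ccccc1
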